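**Plan**

1. Retrosynthetic cuts, in order: both aryl C–Br bonds and the O–CH3 bond (late dibromination of the free phenol); the C4–C5 bond of the bicyclo[3.1.0]hexane (cyclopentane CH2 to cyclopropane CH); the cyclopropene back to an isopropenyl group (one carbon from CHBr3) and the iodoethyl arm back to a vinyl group; the C2–isopropenyl bond at the benzylic quaternary carbon (SN2′ allylic substitution).
2. Enabling feature: C1 (methyl-bearing ring-fusion carbon), C5 (CH) and C6 (CH2) form a cyclopropane in which C5 and C6 differ only by the bond to C4. Written as a 3-alkyl-3-methylcyclopropene, C5 and C6 become two equivalent olefinic CH carbons, C1 is no stereocentre, and the C3–C4 ethylene arm on C2 reaches either olefinic carbon through a five-membered ring.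
3. Forward order: aryl ketone → allylic phosphate → quaternary C2 by copper-catalysed allylic substitution → hydroxyethyl arm → three-membered ring (dibromocarbene, monoreduction, elimination to the cyclopropene) → iodide → radical closure of the cyclopentane, which completes the bicyclo[3.1.0]hexane → phenol → dibromide.
4. Stereochemistry: C2 comes from the chiral NHC–copper catalyst (step 4). C1 and C5 are both set in the ring closure: the tether enforces cis fusion, and the choice between the two diastereotopic olefinic carbons, steered by C2, fixes them relative to C2. The diastereomers made in steps 7 and 8 converge.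

Key step: step 12

Remark: the chiral sulfonate-bearing imidazolinium salt of step 4 is a catalyst component accessible in both antipodes; the antipode that delivers (R)-7 is used. Ketone 1 is taken as purchased.

**Route**

Step 1
Reactants: 1 1-(2-methoxy-4-methylphenyl)ethan-1-one; 2 triethyl phosphonoacetate
Product: 3 ethyl (2E)-3-(2-methoxy-4-methylphenyl)but-2-enoate
Conditions: NaH, THF, 0 °C then reflux; minor (Z)-isomer removed by chromatography
Reagents that add atoms: none
Why: Horner–Wadsworth–Emmons olefination of an aryl methyl ketone should give mainly the (E)-enoate, with the aryl group trans to the ester.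

Step 2
Reactants: 3 ethyl (2E)-3-(2-methoxy-4-methylphenyl)but-2-enoate
Product: 4 (2E)-3-(2-methoxy-4-methylphenyl)but-2-en-1-ol
Conditions: DIBAL-H (i-Bu2AlH, 2.2 equiv), CH2Cl2, −78 °C to 0 °C; aqueous sodium potassium tartrate
Reagents that add atoms: none
Why: 1,2-reduction of the conjugated ester by the aluminium hydride gives the allylic alcohol and leaves the alkene geometry untouched.

Step 3
Reactants: 4 (2E)-3-(2-methoxy-4-methylphenyl)but-2-en-1-ol
Product: 5 diethyl (2E)-3-(2-methoxy-4-methylphenyl)but-2-en-1-yl phosphate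
Conditions: (EtO)2P(O)Cl, Et3N, DMAP (cat), CH2Cl2, 0 °C to 20 °C
Reagents that add atoms: diethyl chlorophosphate, CCOP(=O)(Cl)OCC
Why: O-phosphorylation of the primary allylic alcohol installs the leaving group needed for copper-catalysed allylic substitution.

Step 4
Reactants: 5 diethyl (2E)-3-(2-methoxy-4-methylphenyl)but-2-en-1-yl phosphate; 6 4,4,5,5-tetramethyl-2-(prop-1-en-2-yl)-1,3,2-dioxaborolane
Product: 7 1-[(3R)-2,3-dimethylpenta-1,4-dien-3-yl]-2-methoxy-4-methylbenzene
Conditions: 6 (1.5 equiv), CuCl (5 mol %), chiral sulfonate-bearing imidazolinium salt (NHC precursor, 5.5 mol %), NaOMe (1.5 equiv), THF, 60 °C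
Reagents that add atoms: none
Why: Copper-catalysed enantioselective allylic substitution (SN2′) of a γ,γ-disubstituted allylic phosphate with an alkenyl-B(pin) reagent, in which the NHC–Cu–isopropenyl species formed by boron-to-copper transmetalation adds at the aryl-bearing carbon anti to the phosphate and the chiral NHC selects the alkene face, so that the all-carbon quaternary centre is set as (R).

Step 5
Reactants: 7 1-[(3R)-2,3-dimethylpenta-1,4-dien-3-yl]-2-methoxy-4-methylbenzene
Product: 9 (3R)-3-(2-methoxy-4-methylphenyl)-3,4-dimethylpent-4-en-1-ol, via alkyl catecholboronate 8 (not isolated)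
Conditions: catecholborane (1.2 equiv), RhCl(PPh3)3 (2 mol %), THF, 20 °C; then NaOH, H2O2, 0 °C
Reagents that add atoms: hydrogen peroxide, OO (the oxygen of 9); catecholborane, B1Oc2ccccc2O1 (boron and catechol unit, present only in 8)
Why: Rhodium-catalysed hydroboration is anti-Markovnikov and strongly prefers a monosubstituted alkene over a hindered 1,1-disubstituted one, so only the vinyl group reacts, and oxidation of the C–B bond gives the primary alcohol without touching the quaternary centre.

Step 6
Reactants: 9 (3R)-3-(2-methoxy-4-methylphenyl)-3,4-dimethylpent-4-en-1-ol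
Product: 10 {[(3R)-3-(2-methoxy-4-methylphenyl)-3,4-dimethylpent-4-en-1-yl]oxy}tri(propan-2-yl)silane
Conditions: TIPSCl, imidazole, DMF, 20 °C
Reagents that add atoms: chlorotri(propan-2-yl)silane, CC(C)[Si](Cl)(C(C)C)C(C)C
Why: Silylation of the primary alcohol gives an ether that withstands the aqueous NaOH, Grignard and KOtBu/DMSO conditions of the next three steps.

Step 7
Reactants: 10 {[(3R)-3-(2-methoxy-4-methylphenyl)-3,4-dimethylpent-4-en-1-yl]oxy}tri(propan-2-yl)silane
Product: 11 {[(3S)-3-(2,2-dibromo-1-methylcyclopropyl)-3-(2-methoxy-4-methylphenyl)butyl]oxy}tri(propan-2-yl)silane (both epimers at the new cyclopropane carbon)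
Conditions: CHBr3 (4 equiv), 50 % aqueous NaOH, benzyltriethylammonium chloride (5 mol %), CH2Cl2, 20 °C, vigorous stirring
Reagents that add atoms: bromoform, BrC(Br)Br
Why: Phase-transfer dibromocyclopropanation adds the electrophilic dibromocarbene to the 1,1-disubstituted alkene; the new ring carbon forms without facial control, which does not matter because it stops being a stereocentre in step 9 (the benzylic descriptor becomes S only because the brominated ring now outranks the aryl group).

Step 8
Reactants: 11 {[(3S)-3-(2,2-dibromo-1-methylcyclopropyl)-3-(2-methoxy-4-methylphenyl)butyl]oxy}tri(propan-2-yl)silane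
Product: 12 {[(3S)-3-(2-bromo-1-methylcyclopropyl)-3-(2-methoxy-4-methylphenyl)butyl]oxy}tri(propan-2-yl)silane (mixture of cyclopropane diastereomers)
Conditions: EtMgBr (1.3 equiv), Ti(OiPr)4 (5 mol %), Et2O, 20 °C
Reagents that add atoms: none
Why: Titanium-catalysed hydrodebromination of a gem-dibromocyclopropane with EtMgBr should stop at the monobromide, whose C–Br configuration is irrelevant for the elimination that follows.

Step 9
Reactants: 12 {[(3S)-3-(2-bromo-1-methylcyclopropyl)-3-(2-methoxy-4-methylphenyl)butyl]oxy}tri(propan-2-yl)silane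
Product: 13 {[(3R)-3-(2-methoxy-4-methylphenyl)-3-(1-methylcycloprop-2-en-1-yl)butyl]oxy}tri(propan-2-yl)silane
Conditions: KOtBu (1.5 equiv), DMSO, 20 °C
Reagents that add atoms: none
Why: Base-induced 1,2-dehydrobromination of a 2,2-disubstituted bromocyclopropane is the standard entry to 3,3-disubstituted cyclopropenes, and all diastereomers of 12 converge on one compound because the sp3 ring carbon now carries two identical olefinic arms and has no hydrogen through which the alkene could migrate.

Step 10
Reactants: 13 {[(3R)-3-(2-methoxy-4-methylphenyl)-3-(1-methylcycloprop-2-en-1-yl)butyl]oxy}tri(propan-2-yl)silane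
Product: 14 (3R)-3-(2-methoxy-4-methylphenyl)-3-(1-methylcycloprop-2-en-1-yl)butan-1-ol
Conditions: Bu4NF, AcOH (1:1), THF, 20 °C
Reagents that add atoms: none
Why: Fluoride cleaves the silyl ether, and the acetic acid buffer keeps the liberated alkoxide from adding to the strained alkene.

Step 11
Reactants: 14 (3R)-3-(2-methoxy-4-methylphenyl)-3-(1-methylcycloprop-2-en-1-yl)butan-1-ol
Product: 16 1-[(2R)-4-iodo-2-(1-methylcycloprop-2-en-1-yl)butan-2-yl]-2-methoxy-4-methylbenzene, via primary mesylate 15 (not isolated)
Conditions: MsCl, Et3N, CH2Cl2, −10 °C; solvent exchange; NaI (5 equiv), acetone, 45 °C, dark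
Reagents that add atoms: methanesulfonyl chloride, CS(=O)(=O)Cl (present only in 15); sodium iodide, [Na+].[I-]
Why: Sulfonylation followed by Finkelstein SN2 displacement gives the primary iodide without any electrophilic iodine source that could add to the cyclopropene.

Step 12
Reactants: 16 1-[(2R)-4-iodo-2-(1-methylcycloprop-2-en-1-yl)butan-2-yl]-2-methoxy-4-methylbenzene
Product: 17 1-[(1S,2R,5R)-1,2-dimethylbicyclo[3.1.0]hexan-2-yl]-2-methoxy-4-methylbenzene
Conditions: Bu3SnH (1.3 equiv, 0.05 M), Et3B (0.2 equiv), air, hexane, 0 °C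
Reagents that add atoms: none
Why: Proposed new method: Bu3Sn• takes iodine from 16 and the primary radical adds to the nearer end of the strained C=C of the 3,3-disubstituted cyclopropene, which releases about half of the ring's roughly 54 kcal/mol strain, to give a σ-cyclopropyl radical that is reduced at once by Bu3SnH; the closest known reaction types are the 5-hexenyl radical cyclization and the intermolecular addition of carbon radicals to cyclopropenes (xanthate transfer, photoredox (3+2) annulation to bicyclo[3.1.0]hexanes). The cyclopentane closes in the 5-exo-trig mode, and because the two-carbon tether can reach only the cyclopropene face on which it stands, the ring fusion is necessarily cis, which sets C1 and C5 relative to each other. Their configuration relative to the existing centre C2 depends on which of the two diastereotopic olefinic carbons is attacked, and since the cyclopropene sp3 carbon is not a stereocentre nothing has to be controlled before this step. Attack at the olefinic carbon on the side of the C2 methyl leaves the other CH (the future CH2 bridge) beside the aryl ring and lets the cyclopropene methyl nearly eclipse the small C2 methyl, whereas the alternative presses that methyl against the bulky ortho-methoxyaryl group across the C2–C1 bond, so torsional strain in the substrate should favour the required (1S,2R,5R) isomer. The step also needs iodine abstraction to outrun stannyl addition to the strained alkene, which the near diffusion-controlled C–I abstraction secures, and cyclization to outrun reduction of the primary radical, which strain release, the two fully substituted carbons in the tether and the low Bu3SnH concentration secure.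

Step 13
Reactants: 17 1-[(1S,2R,5R)-1,2-dimethylbicyclo[3.1.0]hexan-2-yl]-2-methoxy-4-methylbenzene
Product: 18 2-[(1S,2R,5R)-1,2-dimethylbicyclo[3.1.0]hexan-2-yl]-5-methylphenol
Conditions: NaSEt (5 equiv), DMF, 120 °C; then pH 7 phosphate buffer
Reagents that add atoms: none
Why: SN2 demethylation of the aryl methyl ether by ethanethiolate frees the phenol under non-acidic conditions, which is required because acid would let the phenol open the neighbouring cyclopropane.

Step 14
Reactants: 18 2-[(1S,2R,5R)-1,2-dimethylbicyclo[3.1.0]hexan-2-yl]-5-methylphenol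
Product: 19 2,4-dibromo-6-[(1S,2R,5R)-1,2-dimethylbicyclo[3.1.0]hexan-2-yl]-3-methylphenol
Conditions: N-bromosuccinimide (2.1 equiv), NaHCO3 (solid), MeCN, 0 °C, dark
Reagents that add atoms: N-bromosuccinimide, O=C1CCC(=O)N1Br
Why: Electrophilic aromatic bromination of the phenol takes place at the two free positions ortho and para to OH (each also ortho to the ring methyl), the other ortho position being blocked by the quaternary substituent, while the bicarbonate keeps the medium free of acid.

**Compound list**

1 | 1-(2-methoxy-4-methylphenyl)ethan-1-one | COc1cc(C)ccc1C(C)=O | starting material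
2 | triethyl phosphonoacetate | CCOC(=O)CP(=O)(OCC)OCC | starting material
3 | ethyl (2E)-3-(2-methoxy-4-methylphenyl)but-2-enoate | CCOC(=O)/C=C(\C)c1ccc(C)cc1OC | intermediate
4 | (2E)-3-(2-methoxy-4-methylphenyl)but-2-en-1-ol | OC/C=C(\C)c1ccc(C)cc1OC | intermediate
5 | diethyl (2E)-3-(2-methoxy-4-methylphenyl)but-2-en-1-yl phosphate | CCOP(=O)(OCC)OC/C=C(\C)c1ccc(C)cc1OC | intermediate
6 | 4,4,5,5-tetramethyl-2-(prop-1-en-2-yl)-1,3,2-dioxaborolane | CC(=C)B1OC(C)(C)C(C)(C)O1 | starting material
7 | 1-[(3R)-2,3-dimethylpenta-1,4-dien-3-yl]-2-methoxy-4-methylbenzene | COc1cc(C)ccc1[C@](C)(C=C)C(C)=C | intermediate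
8 | 2-[(3R)-3-(2-methoxy-4-methylphenyl)-3,4-dimethylpent-4-en-1-yl]-1,3,2-benzodioxaborole | COc1cc(C)ccc1[C@](C)(CCB1Oc2ccccc2O1)C(C)=C | intermediate (not isolated)
9 | (3R)-3-(2-methoxy-4-methylphenyl)-3,4-dimethylpent-4-en-1-ol | COc1cc(C)ccc1[C@](C)(CCO)C(C)=C | intermediate
10 | {[(3R)-3-(2-methoxy-4-methylphenyl)-3,4-dimethylpent-4-en-1-yl]oxy}tri(propan-2-yl)silane | COc1cc(C)ccc1[C@](C)(CCO[Si](C(C)C)(C(C)C)C(C)C)C(C)=C | intermediate
11 | {[(3S)-3-(2,2-dibromo-1-methylcyclopropyl)-3-(2-methoxy-4-methylphenyl)butyl]oxy}tri(propan-2-yl)silane, both epimers at the cyclopropane carbon | COc1cc(C)ccc1[C@](C)(CCO[Si](C(C)C)(C(C)C)C(C)C)C1(C)CC1(Br)Br | intermediate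
12 | {[(3S)-3-(2-bromo-1-methylcyclopropyl)-3-(2-methoxy-4-methylphenyl)butyl]oxy}tri(propan-2-yl)silane, mixture of cyclopropane diastereomers | COc1cc(C)ccc1[C@](C)(CCO[Si](C(C)C)(C(C)C)C(C)C)C1(C)CC1Br | intermediate
13 | {[(3R)-3-(2-methoxy-4-methylphenyl)-3-(1-methylcycloprop-2-en-1-yl)butyl]oxy}tri(propan-2-yl)silane | COc1cc(C)ccc1[C@](C)(CCO[Si](C(C)C)(C(C)C)C(C)C)C1(C)C=C1 | intermediate
14 | (3R)-3-(2-methoxy-4-methylphenyl)-3-(1-methylcycloprop-2-en-1-yl)butan-1-ol | COc1cc(C)ccc1[C@](C)(CCO)C1(C)C=C1 | intermediate
15 | (3R)-3-(2-methoxy-4-methylphenyl)-3-(1-methylcycloprop-2-en-1-yl)butyl methanesulfonate | COc1cc(C)ccc1[C@](C)(CCOS(C)(=O)=O)C1(C)C=C1 | intermediate (not isolated)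
16 | 1-[(2R)-4-iodo-2-(1-methylcycloprop-2-en-1-yl)butan-2-yl]-2-methoxy-4-methylbenzene | COc1cc(C)ccc1[C@](C)(CCI)C1(C)C=C1 | intermediate
17 | 1-[(1S,2R,5R)-1,2-dimethylbicyclo[3.1.0]hexan-2-yl]-2-methoxy-4-methylbenzene | COc1cc(C)ccc1[C@]1(C)CC[C@@H]2C[C@@]21C | intermediate
18 | 2-[(1S,2R,5R)-1,2-dimethylbicyclo[3.1.0]hexan-2-yl]-5-methylphenol | Oc1cc(C)ccc1[C@]1(C)CC[C@@H]2C[C@@]21C | intermediate
19 | 2,4-dibromo-6-[(1S,2R,5R)-1,2-dimethylbicyclo[3.1.0]hexan-2-yl]-3-methylphenol | Cc1c(Br)cc([C@]2(C)CC[C@@H]3C[C@@]32C)c(O)c1Br | target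

**Step count**

Total: 14 steps. Longest linear sequence: 14 steps (1 → 19).

**Steps most likely to fail**

1. Step 12 (the step beyond known chemistry). The two diastereotopic olefinic carbons may be discriminated poorly, so that the C1/C5-epimeric bicycle forms alongside; the primary radical may be reduced before it cyclizes; the stannyl radical may add to the strained alkene. The fallback uses known chemistry, sets out from 9 and returns at 18. Iodination of 9 (PPh3, I2, imidazole) should give 1-[(3R)-5-iodo-2,3-dimethylpent-1-en-3-yl]-2-methoxy-4-methylbenzene F1. Copper-catalysed coupling with CH2=CHMgBr (CuI cat, THF) should give the 1,6-diene 1-[(3R)-2,3-dimethylhepta-1,6-dien-3-yl]-2-methoxy-4-methylbenzene F2. Ring-closing metathesis with second-generation Grubbs catalyst should close the cyclopentene 1-[(1R)-1,2-dimethylcyclopent-2-en-1-yl]-2-methoxy-4-methylbenzene F3. Demethylation with NaSEt in DMF should give 2-[(1R)-1,2-dimethylcyclopent-2-en-1-yl]-5-methylphenol F4. A Simmons–Smith cyclopropanation (Et2Zn, CH2I2, CH2Cl2), directed by the zinc phenoxide, should deliver CH2 to the alkene face syn to the aryl group and give 18. This route forms the C1–C6 and C5–C6 bonds last instead of C4–C5.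

2. Step 4. Allyl transfer to the hindered γ-carbon next to the ortho-substituted ring may be slow or unselective, which would erode the enantioselectivity or let direct (SN2) substitution compete. The fallback sets out from 1 and returns at 7; it replaces catalyst control by a stereospecific lithiation–borylation.
   - Corey–Bakshi–Shibata reduction of 1 ((R)-2-methyl-CBS-oxazaborolidine, BH3·SMe2) should give (1S)-1-(2-methoxy-4-methylphenyl)ethan-1-ol F5.
   - Carbamoylation (i-Pr2NCOCl, Et3N, toluene, reflux) should give (1S)-1-(2-methoxy-4-methylphenyl)ethyl N,N-di(propan-2-yl)carbamate F6.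
   - Deprotonation with s-BuLi (Et2O, −78 °C) should give the configurationally stable α-lithiated carbamate F7. Addition of 6 should give, with retention, the lithium boronate complex F8.
   - On warming, 1,2-migration of the isopropenyl group with inversion and loss of the carbamate should give the tertiary boronic ester 2-[(2S)-2-(2-methoxy-4-methylphenyl)-3-methylbut-3-en-2-yl]-4,4,5,5-tetramethyl-1,3,2-dioxaborolane F9.
   - Zweifel olefination: CH2=CHMgBr in THF/DMSO should give the vinyl boronate complex F10. I2 should trigger 1,2-migration with retention to the β-iodoalkyl boronic ester 2-[(3R)-1-iodo-3-(2-methoxy-4-methylphenyl)-3,4-dimethylpent-4-en-2-yl]-4,4,5,5-tetramethyl-1,3,2-dioxaborolane F11. NaOMe should then effect anti-elimination to 7.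

3. Step 5. Site selectivity between the two terminal alkenes may be incomplete (hydroboration of the isopropenyl group), or rhodium hydride may isomerize an alkene. The fallback sets out from 7 and returns at 11; it reverses the order of the two alkene functionalisations, so that the selective event is carbene addition, which favours the more substituted alkene. Phase-transfer dibromocyclopropanation of 7 (CHBr3, aqueous NaOH, benzyltriethylammonium chloride) should give 1-[(2S)-2-(2,2-dibromo-1-methylcyclopropyl)but-3-en-2-yl]-2-methoxy-4-methylbenzene F12. Hydroboration of the only remaining alkene with 9-BBN should give the B-alkyl-9-borabicyclo[3.3.1]nonane F13, and oxidation (NaOH, H2O2) should give (3S)-3-(2,2-dibromo-1-methylcyclopropyl)-3-(2-methoxy-4-methylphenyl)butan-1-ol F14. Silylation (TIPSCl, imidazole) should then give 11.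

Further compounds

F1 | step 12 | 1-[(3R)-5-iodo-2,3-dimethylpent-1-en-3-yl]-2-methoxy-4-methylbenzene | COc1cc(C)ccc1[C@](C)(CCI)C(C)=C
F2 | step 12 | 1-[(3R)-2,3-dimethylhepta-1,6-dien-3-yl]-2-methoxy-4-methylbenzene | COc1cc(C)ccc1[C@](C)(CCC=C)C(C)=C
F3 | step 12 | 1-[(1R)-1,2-dimethylcyclopent-2-en-1-yl]-2-methoxy-4-methylbenzene | COc1cc(C)ccc1[C@]1(C)CCC=C1C
F4 | step 12 | 2-[(1R)-1,2-dimethylcyclopent-2-en-1-yl]-5-methylphenol | Oc1cc(C)ccc1[C@]1(C)CCC=C1C
F5 | step 4 | (1S)-1-(2-methoxy-4-methylphenyl)ethan-1-ol | C[C@H](O)c1ccc(C)cc1OC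
F6 | step 4 | (1S)-1-(2-methoxy-4-methylphenyl)ethyl N,N-di(propan-2-yl)carbamate | C[C@H](OC(=O)N(C(C)C)C(C)C)c1ccc(C)cc1OC
F7 | step 4 | (1S)-1-lithio-1-(2-methoxy-4-methylphenyl)ethyl N,N-di(propan-2-yl)carbamate | C[C@]([Li])(OC(=O)N(C(C)C)C(C)C)c1ccc(C)cc1OC
F8 | step 4 | lithium boronate complex of F7 and 6 (isopropenyl and carbamoyloxyalkyl groups on tetracoordinate boron) | C[C@]([B-]1(C(C)=C)OC(C)(C)C(C)(C)O1)(OC(=O)N(C(C)C)C(C)C)c1ccc(C)cc1OC.[Li+]
F9 | step 4 | 2-[(2S)-2-(2-methoxy-4-methylphenyl)-3-methylbut-3-en-2-yl]-4,4,5,5-tetramethyl-1,3,2-dioxaborolane | C[C@@](B1OC(C)(C)C(C)(C)O1)(C(C)=C)c1ccc(C)cc1OC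
F10 | step 4 | bromomagnesium vinyl boronate complex of F9 | C[C@@]([B-]1(C=C)OC(C)(C)C(C)(C)O1)(C(C)=C)c1ccc(C)cc1OC.[Mg+2].[Br-]
F11 | step 4 | 2-[(3R)-1-iodo-3-(2-methoxy-4-methylphenyl)-3,4-dimethylpent-4-en-2-yl]-4,4,5,5-tetramethyl-1,3,2-dioxaborolane, both epimers at the boron-bearing carbon | C[C@@](C(CI)B1OC(C)(C)C(C)(C)O1)(C(C)=C)c1ccc(C)cc1OC
F12 | step 5 | 1-[(2S)-2-(2,2-dibromo-1-methylcyclopropyl)but-3-en-2-yl]-2-methoxy-4-methylbenzene, both epimers at the cyclopropane carbon | COc1cc(C)ccc1[C@](C)(C=C)C1(C)CC1(Br)Br
F13 | step 5 | 9-[(3S)-3-(2,2-dibromo-1-methylcyclopropyl)-3-(2-methoxy-4-methylphenyl)butyl]-9-borabicyclo[3.3.1]nonane | COc1cc(C)ccc1[C@](C)(CCB1C2CCCC1CCC2)C1(C)CC1(Br)Br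
F14 | step 5 | (3S)-3-(2,2-dibromo-1-methylcyclopropyl)-3-(2-methoxy-4-methylphenyl)butan-1-ol | COc1cc(C)ccc1[C@](C)(CCO)C1(C)CC1(Br)Br
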